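**Retrosynthetic overview**

- The strategy rests on ring B, the central phenol (C1 CH2CH2–ring A, C2 and C6 4-hydroxybenzyl, C3–H, C4–H, C5–OH). Its C2–C3–C4–C5(–O) run is a 2-(arylmethyl)furan whose ring oxygen becomes the C5 phenol oxygen, and its C6–C1 edge is an alkyne.
- The bibenzyl C–C bond comes from a stilbene, made by Horner–Wadsworth–Emmons coupling of a ring-B benzylphosphonate with the ring-A aldehyde. One hydrogenation then saturates the alkene and removes all four benzyl ethers.
- Ring B comes from a Diels–Alder reaction of 2-[4-(benzyloxy)benzyl]furan with methyl 4-[4-(benzyloxy)phenyl]but-2-ynoate, followed by acid opening of the oxygen bridge to the 2,6-bis(arylmethyl)-3-hydroxybenzoate. The ester carbon becomes the ring-B-side CH2 of the ethano bridge.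
- Both cycloaddition partners come from 4-(benzyloxy)benzyl chloride: alkylation of 2-furyllithium, and copper-catalysed ethynylation followed by carboxylation.
- Ring A and the two 4-oxygenated benzyl rings are bought; ring B is the only ring formed (step 4).

Key step: step 4

Remark: the target has no stereocentre. The bridged adduct 10 is a racemate whose bridgehead centres vanish on aromatisation, and the alkene geometry of 18 is irrelevant because the double bond is hydrogenated. The aluminium Lewis acid of step 4 is taken as destroyed on aqueous work-up.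

**Route**

Step 1
Reactants: 1 furan; 2 4-(benzyloxy)benzyl chloride
Product: 4 2-[4-(benzyloxy)benzyl]furan, via 2-furyllithium 3 (not isolated)
Conditions: furan (2 equiv), n-BuLi (1.1 equiv), THF, −78 → 0 °C, 1 h; then 2, −78 °C → rt
Reagents that add atoms: none
Why: α-Lithiation of furan and SN2 alkylation of 2-furyllithium with the activated benzylic chloride should give the 2-(arylmethyl)furan, the excess of furan suppressing 2,5-dialkylation.

Step 2
Reactants: 2 4-(benzyloxy)benzyl chloride; 5 ethynylmagnesium bromide
Product: 6 1-(benzyloxy)-4-(prop-2-yn-1-yl)benzene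
Conditions: 5 (2.5 equiv, 0.5 M in THF), CuCl (10 mol%), THF, 50 °C
Reagents that add atoms: none
Why: Copper-catalysed sp–sp3 cross-coupling of an alkynyl Grignard reagent with a benzylic halide should give the 3-arylpropyne; excess Grignard reagent limits double benzylation and a short reaction time limits propargyl-to-allenyl isomerisation.

Step 3
Reactants: 6 1-(benzyloxy)-4-(prop-2-yn-1-yl)benzene; 7 methyl chloroformate
Product: 9 methyl 4-[4-(benzyloxy)phenyl]but-2-ynoate, via lithium acetylide 8 (not isolated)
Conditions: n-BuLi (1.05 equiv), THF, −78 °C; cannulated into 7 (2 equiv), THF, −78 °C; NH4Cl quench at −78 °C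
Reagents that add atoms: none
Why: Acylation of the lithium acetylide with methyl chloroformate (alkoxycarbonylation of a terminal alkyne) should give the ynoate, and inverse addition at low temperature keeps the acetylide from deprotonating the doubly activated CH2 of the product.

Step 4
Reactants: 4 2-[4-(benzyloxy)benzyl]furan; 9 methyl 4-[4-(benzyloxy)phenyl]but-2-ynoate
Product: 11 methyl 2,6-bis[4-(benzyloxy)benzyl]-3-hydroxybenzoate, via 7-oxanorbornadiene adduct 10 (not isolated)
Conditions: 4 (1.5 equiv), EtAlCl2 (1.5 equiv), CH2Cl2, −78 → 0 °C; then BF3·OEt2 (0.2 equiv), 0 °C → rt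
Reagents that add atoms: none
Why: EtAlCl2 binds the ester carbonyl of 9, lowers the alkyne LUMO and concentrates it on the β-carbon (C3 of the butynoate, which carries the arylmethyl group), so that furan 4, whose HOMO is largest at its unsubstituted C5, should add in a concerted but strongly asynchronous [4+2] sense (in the limit a Michael-type attack followed by collapse of the zwitterion), forming the bonds furan C5–alkyne C3 and furan C2–alkyne C2. This intermolecular cycloaddition closes the six-membered carbocycle of ring B as the 7-oxabicyclo[2.2.1]hepta-2,5-diene 10, whose two bridgehead stereocentres are tied to each other by the oxygen bridge, arise as a racemate and are erased in the next event. The Lewis acid, completed by BF3·OEt2, then ionises the C–O bond at the quaternary bridgehead to a tertiary pentadienyl cation with charge on C1, C3 and C5 of the bicycle and none on the ester-bearing C2, and deprotonation at the hydrogen-bearing bridgehead aromatises the ring, leaving the hydroxyl on the carbon that was the free furan α-position. The closest known reaction type is the Lewis-acid-promoted Diels–Alder reaction of furans with acetylenic esters together with the acid isomerisation of the resulting 7-oxanorbornadienes to 3-hydroxybenzoates. The step needs the ortho orientation of the two unsymmetrical partners, secured by pairing the nucleophilic free α-carbon of the furan with the electrophilic β-carbon of the ynoate, and it needs bridge opening towards the arylmethyl-bearing carbon, secured by the tertiary cation that is insulated from the ester. It also needs the furan to outcompete the two alkoxyarene rings as the nucleophile and the benzyl ethers to survive, for which an alkylaluminium chloride at low temperature is chosen over AlCl3.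

Step 5
Reactants: 11 methyl 2,6-bis[4-(benzyloxy)benzyl]-3-hydroxybenzoate
Product: 12 methyl 3-(benzyloxy)-2,6-bis[4-(benzyloxy)benzyl]benzoate
Conditions: BnBr (1.3 equiv), K2CO3 (2 equiv), DMF, 40 °C
Reagents that add atoms: benzyl bromide, BrCc1ccccc1
Why: Williamson ether synthesis on the phenol should proceed cleanly, the hindered methyl ester and the diarylmethane CH2 groups being inert to K2CO3.

Step 6
Reactants: 12 methyl 3-(benzyloxy)-2,6-bis[4-(benzyloxy)benzyl]benzoate
Product: 13 [3-(benzyloxy)-2,6-bis[4-(benzyloxy)benzyl]phenyl]methanol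
Conditions: LiAlH4 (2 equiv), THF, 0 °C → reflux; Fieser work-up
Reagents that add atoms: none
Why: Hydride reduction of the di-ortho-substituted ester with LiAlH4 at reflux should give the primary benzylic alcohol without touching the aryl benzyl ethers.

Step 7
Reactants: 13 [3-(benzyloxy)-2,6-bis[4-(benzyloxy)benzyl]phenyl]methanol
Product: 14 1-(benzyloxy)-2,4-bis[4-(benzyloxy)benzyl]-3-(bromomethyl)benzene
Conditions: CBr4 (1.3 equiv), PPh3 (1.3 equiv), CH2Cl2, 0 °C → rt
Reagents that add atoms: carbon tetrabromide, BrC(Br)(Br)Br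
Why: The Appel reaction converts the benzylic alcohol into the bromide under neutral conditions, which avoids acid-induced Friedel–Crafts closure onto the neighbouring arylmethyl rings.

Step 8
Reactants: 14 1-(benzyloxy)-2,4-bis[4-(benzyloxy)benzyl]-3-(bromomethyl)benzene
Product: 15 diethyl [3-(benzyloxy)-2,6-bis[4-(benzyloxy)benzyl]benzyl]phosphonate
Conditions: P(OEt)3 (neat, excess), 130 °C; excess removed in vacuo
Reagents that add atoms: triethyl phosphite, CCOP(OCC)OCC
Why: The Michaelis–Arbuzov reaction of a benzylic bromide with triethyl phosphite should give the phosphonate, volatile bromoethane leaving the mixture.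

Step 9
Reactants: 16 3-hydroxy-5-methoxybenzaldehyde
Product: 17 3-(benzyloxy)-5-methoxybenzaldehyde
Conditions: BnBr (1.2 equiv), K2CO3 (2 equiv), acetone, reflux
Reagents that add atoms: benzyl bromide, BrCc1ccccc1
Why: Williamson ether synthesis masks the ring-A phenol as the same benzyl ether used elsewhere, so that one final hydrogenolysis frees all phenols.

Step 10
Reactants: 15 diethyl [3-(benzyloxy)-2,6-bis[4-(benzyloxy)benzyl]benzyl]phosphonate; 17 3-(benzyloxy)-5-methoxybenzaldehyde
Product: 18 1-(benzyloxy)-3-[(E)-2-[3-(benzyloxy)-5-methoxyphenyl]ethenyl]-2,4-bis[4-(benzyloxy)benzyl]benzene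
Conditions: 17 (1.2 equiv), KOtBu (1.3 equiv), THF, 0 °C → rt
Reagents that add atoms: none
Why: Horner–Wadsworth–Emmons olefination of the unhindered aromatic aldehyde with the benzylic phosphonate anion should give the (E)-stilbene, whose geometry is of no consequence for the next step.

Step 11
Reactants: 18 1-(benzyloxy)-3-[(E)-2-[3-(benzyloxy)-5-methoxyphenyl]ethenyl]-2,4-bis[4-(benzyloxy)benzyl]benzene
Product: 19 3-[2-[3-hydroxy-2,6-bis(4-hydroxybenzyl)phenyl]ethyl]-5-methoxyphenol (target)
Conditions: H2 (1 atm), 10% Pd/C, THF–MeOH (1:1), rt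
Reagents that add atoms: none
Why: Heterogeneous catalytic hydrogenation should saturate the stilbene double bond and hydrogenolyse all four aryl benzyl ethers in one operation, while the aryl methyl ether and the diarylmethane C–C bonds are stable.

**Compound list**

1 | furan | c1ccoc1 | starting material
2 | 4-(benzyloxy)benzyl chloride | ClCc1ccc(OCc2ccccc2)cc1 | starting material
3 | 2-furyllithium | [Li]c1ccco1 | intermediate
4 | 2-[4-(benzyloxy)benzyl]furan | c1coc(Cc2ccc(OCc3ccccc3)cc2)c1 | intermediate
5 | ethynylmagnesium bromide | C#C[Mg]Br | starting material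
6 | 1-(benzyloxy)-4-(prop-2-yn-1-yl)benzene | C#CCc1ccc(OCc2ccccc2)cc1 | intermediate
7 | methyl chloroformate | COC(Cl)=O | starting material
8 | [3-[4-(benzyloxy)phenyl]prop-1-yn-1-yl]lithium (lithium acetylide) | [Li]C#CCc1ccc(OCc2ccccc2)cc1 | intermediate
9 | methyl 4-[4-(benzyloxy)phenyl]but-2-ynoate | COC(=O)C#CCc1ccc(OCc2ccccc2)cc1 | intermediate
10 | methyl 1,3-bis[4-(benzyloxy)benzyl]-7-oxabicyclo[2.2.1]hepta-2,5-diene-2-carboxylate (racemic, one enantiomer drawn) | COC(=O)C1=C(Cc3ccc(OCc4ccccc4)cc3)[C@@H]2C=C[C@@]1(Cc5ccc(OCc6ccccc6)cc5)O2 | intermediate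
11 | methyl 2,6-bis[4-(benzyloxy)benzyl]-3-hydroxybenzoate | COC(=O)c1c(Cc2ccc(OCc3ccccc3)cc2)ccc(O)c1Cc1ccc(OCc2ccccc2)cc1 | intermediate
12 | methyl 3-(benzyloxy)-2,6-bis[4-(benzyloxy)benzyl]benzoate | COC(=O)c1c(Cc2ccc(OCc3ccccc3)cc2)ccc(OCc2ccccc2)c1Cc1ccc(OCc2ccccc2)cc1 | intermediate
13 | [3-(benzyloxy)-2,6-bis[4-(benzyloxy)benzyl]phenyl]methanol | OCc1c(Cc2ccc(OCc3ccccc3)cc2)ccc(OCc2ccccc2)c1Cc1ccc(OCc2ccccc2)cc1 | intermediate
14 | 1-(benzyloxy)-2,4-bis[4-(benzyloxy)benzyl]-3-(bromomethyl)benzene | BrCc1c(Cc2ccc(OCc3ccccc3)cc2)ccc(OCc2ccccc2)c1Cc1ccc(OCc2ccccc2)cc1 | intermediate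
15 | diethyl [3-(benzyloxy)-2,6-bis[4-(benzyloxy)benzyl]benzyl]phosphonate | CCOP(=O)(OCC)Cc1c(Cc2ccc(OCc3ccccc3)cc2)ccc(OCc2ccccc2)c1Cc1ccc(OCc2ccccc2)cc1 | intermediate
16 | 3-hydroxy-5-methoxybenzaldehyde | COc1cc(O)cc(C=O)c1 | starting material
17 | 3-(benzyloxy)-5-methoxybenzaldehyde | COc1cc(OCc2ccccc2)cc(C=O)c1 | intermediate
18 | 1-(benzyloxy)-3-[(E)-2-[3-(benzyloxy)-5-methoxyphenyl]ethenyl]-2,4-bis[4-(benzyloxy)benzyl]benzene | COc1cc(OCc2ccccc2)cc(/C=C/c2c(Cc3ccc(OCc4ccccc4)cc3)ccc(OCc3ccccc3)c2Cc2ccc(OCc3ccccc3)cc2)c1 | intermediate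
19 | 3-[2-[3-hydroxy-2,6-bis(4-hydroxybenzyl)phenyl]ethyl]-5-methoxyphenol | COc1cc(O)cc(CCc2c(Cc3ccc(O)cc3)ccc(O)c2Cc2ccc(O)cc2)c1 | target

**Step count**

Total: 11 steps. Longest linear sequence: 9 steps (steps 2, 3, 4, 5, 6, 7, 8, 10 and 11, from 4-(benzyloxy)benzyl chloride 2).

**Steps most likely to fail**

1. Step 4. Several processes could defeat it:
   - The internal, singly activated alkyne may be too sluggish a dienophile.
   - The furan C5 may add to the ynoate in a conjugate sense without ring closure, ending in an open 2-alkenylfuran.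
   - The Lewis acid may strip benzyl ethers or oligomerise the furan.

   The fallback sets out from 4 and 2 and returns to the route at 12.
   - Methyl propiolate is brominated (NBS, AgNO3 cat., acetone) to methyl 3-bromopropiolate F1, a far more reactive dienophile that adds to 2-substituted furans thermally and with the same orientation.
   - With 4 in toluene at 80 °C it should give racemic methyl 1-[4-(benzyloxy)benzyl]-3-bromo-7-oxabicyclo[2.2.1]hepta-2,5-diene-2-carboxylate F2.
   - BF3·OEt2 in CH2Cl2 should open the bridge to methyl 6-[4-(benzyloxy)benzyl]-2-bromo-3-hydroxybenzoate F3.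
   - O-Benzylation (BnBr, K2CO3, DMF) should give methyl 3-(benzyloxy)-6-[4-(benzyloxy)benzyl]-2-bromobenzoate F4.
   - Negishi coupling of F4 with [4-(benzyloxy)benzyl]zinc chloride F5 (from 2, Zn dust, LiCl, THF) under Pd(OAc)2/SPhos in THF at 60 °C installs the second arylmethyl group and delivers 12, from which step 6 follows.

2. Step 3. The acetylide, or any excess base, may deprotonate the benzylic, ester-activated CH2 of the product and isomerise the ynoate to the conjugated allenoate; double acylation is a lesser risk. The fallback sets out from 6 and returns at 9. Oxidative methoxycarbonylation of the terminal alkyne (PdCl2 cat., CuCl2 2 equiv, NaOAc, CO 1 atm, MeOH, rt) installs the ester without any strong base. No new compound is made (F0).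

3. Step 10. The carbanion of phosphonate 15 is flanked by two arylmethyl groups, so its addition to the aldehyde may be slow and the olefination incomplete. The fallback reverses the roles of the partners; it sets out from 13 and 17 and returns at 18.
   - Alcohol 13 is oxidised (MnO2, CH2Cl2, rt) to 3-(benzyloxy)-2,6-bis[4-(benzyloxy)benzyl]benzaldehyde F6.
   - Aldehyde 17 is reduced (NaBH4, MeOH, 0 °C) to [3-(benzyloxy)-5-methoxyphenyl]methanol F7.
   - F7 is converted with PPh3·HBr (MeCN, reflux) into [3-(benzyloxy)-5-methoxybenzyl]triphenylphosphonium bromide F8.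
   - Wittig reaction of the unhindered ylide from F8 (KOtBu, THF, 0 °C → rt) with F6 should give 18 together with its (Z)-isomer, 1-(benzyloxy)-3-[(Z)-2-[3-(benzyloxy)-5-methoxyphenyl]ethenyl]-2,4-bis[4-(benzyloxy)benzyl]benzene F9. Both are carried into step 11 and converge on 19.

Further compounds
F1 | step 4 | methyl 3-bromopropiolate | COC(=O)C#CBr
F2 | step 4 | methyl 1-[4-(benzyloxy)benzyl]-3-bromo-7-oxabicyclo[2.2.1]hepta-2,5-diene-2-carboxylate (racemic, one enantiomer drawn) | COC(=O)C1=C(Br)[C@@H]2C=C[C@@]1(Cc3ccc(OCc4ccccc4)cc3)O2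
F3 | step 4 | methyl 6-[4-(benzyloxy)benzyl]-2-bromo-3-hydroxybenzoate | COC(=O)c1c(Br)c(O)ccc1Cc1ccc(OCc2ccccc2)cc1
F4 | step 4 | methyl 3-(benzyloxy)-6-[4-(benzyloxy)benzyl]-2-bromobenzoate | COC(=O)c1c(Br)c(OCc2ccccc2)ccc1Cc1ccc(OCc2ccccc2)cc1
F5 | step 4 | [4-(benzyloxy)benzyl]zinc chloride | Cl[Zn]Cc1ccc(OCc2ccccc2)cc1
F0 | step 3 | none | none
F6 | step 10 | 3-(benzyloxy)-2,6-bis[4-(benzyloxy)benzyl]benzaldehyde | O=Cc1c(Cc2ccc(OCc3ccccc3)cc2)ccc(OCc2ccccc2)c1Cc1ccc(OCc2ccccc2)cc1
F7 | step 10 | [3-(benzyloxy)-5-methoxyphenyl]methanol | COc1cc(OCc2ccccc2)cc(CO)c1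
F8 | step 10 | [3-(benzyloxy)-5-methoxybenzyl]triphenylphosphonium bromide | COc1cc(OCc2ccccc2)cc(C[P+](c2ccccc2)(c2ccccc2)c2ccccc2)c1.[Br-]
F9 | step 10 | 1-(benzyloxy)-3-[(Z)-2-[3-(benzyloxy)-5-methoxyphenyl]ethenyl]-2,4-bis[4-(benzyloxy)benzyl]benzene | COc1cc(OCc2ccccc2)cc(/C=C\c2c(Cc3ccc(OCc4ccccc4)cc3)ccc(OCc3ccccc3)c2Cc2ccc(OCc3ccccc3)cc2)c1
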